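The route rests on cutting the aryl ether bond O1–C8a of the pyran ring. C2 is a fully substituted, linalool-like carbinol carbon (methyl, six-carbon chain, C3). A Z C3=C4 alkene holds its oxygen next to C8a of ring A, adjacent to the oxygenated C8. Palladium-catalysed intramolecular O-arylation of this β-hydrogen-free tertiary alkoxide by a C8a bromide closes the 2H-pyran in one operation and leaves all four bonds at C2 untouched. The precursor is a tris-TIPS-protected Z-styryl tertiary alcohol that carries the ortho bromide and the complete dihydrochalcone arm. Its R centre comes from Sharpless epoxidation of geraniol.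

Key step: step 12

Remarks on the chemistry (chromene numbering; ring A = benzo ring of the chromene, ring B = resorcinol ring; TIPS = triisopropylsilyl)
- **Configuration.** C2 of the target is R (O1 > C3 > CH2 > CH3). This priority order holds from epoxide to alkynol to chromene, so the (2R,3R)-epoxide of geraniol is needed, which means the D-(−)-tartrate series.
- **Position of the iodide.** Electrophilic iodination of a 3-bromo-4-hydroxyaryl carbonyl compound would enter ortho to the phenol, at the future C7. The C4a iodide lies between the carbonyl-bearing carbon and the bromide, so it is installed by directed magnesiation of the benzoate.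
- **Protecting groups.** All three phenols are carried as TIPS ethers. A smaller aryl silyl ether next to the bromide would be at risk from hot Cs2CO3 and from the selenolate.
- **Three-carbon arm.** The arm is built by enolate alkylation. This avoids a hydroxide-mediated aldol condensation, which would strip aryl silyl ethers. It also avoids an enone reduction in the presence of aryl halides.
- **Handling after ring closure.** 2H-Chromenes can open under light or strong heating to o-quinone methides, which would erase C2. From step 12 on, everything is run in the dark and at or below 80 °C.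
- **Assumption.** The side-chain epoxide is carried as a mixture of epimers at its CH carbon, because that centre is erased in the following step.

Step 1
Reactants: 1 geraniol
Product: 2 (2R,3R)-2,3-epoxygeraniol
Conditions: Ti(OiPr)4 (5 mol %), D-(−)-diethyl tartrate (7 mol %), tBuOOH (1.5 equiv), 4 Å molecular sieves, CH2Cl2, −20 °C
Reagents that add atoms: tert-butyl hydroperoxide, CC(C)(C)OO
Why: Sharpless asymmetric epoxidation, in which the allylic hydroxyl docks the 2,3-alkene on the titanium tartrate complex so that the remote trisubstituted alkene is left alone and the D-(−)-tartrate directs oxygen to the face that gives the (2R,3R)-epoxide, thereby setting the carbon that becomes C2.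

Step 2
Reactants: 2 (2R,3R)-2,3-epoxygeraniol
Product: 3 (2R,3S)-3-(chloromethyl)-2-methyl-2-(4-methylpent-3-en-1-yl)oxirane
Conditions: PPh3, CCl4, NaHCO3, reflux
Reagents that add atoms: carbon tetrachloride, ClC(Cl)(Cl)Cl
Why: Appel chlorination of the primary alcohol proceeds under buffered, essentially neutral conditions, so the acid-sensitive trisubstituted epoxide should survive with both centres unchanged (the descriptor of the CH carbon becomes S only because CH2Cl outranks the ring carbon).

Step 3
Reactants: 3 (2R,3S)-3-(chloromethyl)-2-methyl-2-(4-methylpent-3-en-1-yl)oxirane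
Product: 5 (R)-3,7-dimethyloct-6-en-1-yn-3-ol, via chloroalkenol lithium alkoxide 4 (not isolated)
Conditions: n-BuLi (3.3 equiv), THF, −78 → −30 °C; then H2O
Reagents that add atoms: none
Why: Base-induced fragmentation of a 2,3-epoxy chloride, in which deprotonation next to chlorine opens the oxirane by β-elimination and a second dehydrochlorination turns the chloroalkene into the terminal alkyne, while the C–O bond at the quaternary carbon is never broken, so R is retained.

Step 4
Reactants: 6 methyl 3-bromo-4-hydroxybenzoate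
Product: 7 methyl 3-bromo-4-(triisopropylsilyloxy)benzoate
Conditions: TIPSCl (1.2 equiv), imidazole (2.5 equiv), DMF, rt
Reagents that add atoms: chlorotriisopropylsilane, CC(C)[Si](Cl)(C(C)C)C(C)C
Why: Routine imidazole-promoted silylation of a phenol, the bulky TIPS group being chosen for base stability in later steps and because it shields the adjacent ring hydrogen from metalation.

Step 5
Reactants: 7 methyl 3-bromo-4-(triisopropylsilyloxy)benzoate
Product: 9 methyl 3-bromo-2-iodo-4-(triisopropylsilyloxy)benzoate, via arylmagnesium chloride 8 (not isolated)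
Conditions: TMPMgCl·LiCl (1.3 equiv), THF, −10 → 0 °C; then I2, THF, −30 °C → rt
Reagents that add atoms: iodine, II
Why: Directed ortho-magnesiation followed by iodolysis, in which the ester carbonyl guides the hindered amide base to the one hydrogen that is acidified by two flanking groups (ester and bromine), the resulting arylmagnesium chloride being stable towards ester attack and aryne formation at this temperature.

Step 6
Reactants: 9 methyl 3-bromo-2-iodo-4-(triisopropylsilyloxy)benzoate
Product: 10 [3-bromo-2-iodo-4-(triisopropylsilyloxy)phenyl]methanol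
Conditions: iBu2AlH (2.5 equiv), CH2Cl2, −78 → 0 °C; aq potassium sodium tartrate
Reagents that add atoms: none
Why: Hydride reduction of the ester by iBu2AlH should stop at the benzylic alcohol without touching the aryl iodide, the aryl bromide or the silyl ether.

Step 7
Reactants: 10 [3-bromo-2-iodo-4-(triisopropylsilyloxy)phenyl]methanol
Product: 11 [2-bromo-4-(bromomethyl)-3-iodophenoxy]triisopropylsilane
Conditions: CBr4, PPh3, CH2Cl2, 0 °C
Reagents that add atoms: carbon tetrabromide, BrC(Br)(Br)Br
Why: Appel bromination converts the benzylic alcohol into the bromide under neutral conditions that the aryl silyl ether tolerates.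

Step 8
Reactants: 12 2,4-dihydroxyacetophenone
Product: 13 1-[2,4-bis(triisopropylsilyloxy)phenyl]ethan-1-one
Conditions: TIPSCl (2.6 equiv), imidazole (5 equiv), DMAP (0.1 equiv), DMF, 50 °C
Reagents that add atoms: chlorotriisopropylsilane, CC(C)[Si](Cl)(C(C)C)C(C)C
Why: Imidazole/DMAP-promoted silylation, where gentle heating overcomes the hydrogen bond of the ortho phenol to the carbonyl group and the use of the chloride instead of the triflate avoids enol silylation of the ketone.

Step 9
Reactants: 13 1-[2,4-bis(triisopropylsilyloxy)phenyl]ethan-1-one; 11 [2-bromo-4-(bromomethyl)-3-iodophenoxy]triisopropylsilane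
Product: 15 3-[3-bromo-2-iodo-4-(triisopropylsilyloxy)phenyl]-1-[2,4-bis(triisopropylsilyloxy)phenyl]propan-1-one, via lithium enolate 14 (not isolated)
Conditions: 13 (1.6 equiv), LiN(SiMe3)2 (1.5 equiv), THF, −78 °C; then 11 (1.0 equiv), DMPU, −78 → −20 °C
Reagents that add atoms: none
Why: Alkylation of a kinetic lithium enolate by SN2 displacement at a reactive benzylic bromide builds the saturated three-carbon arm directly, an excess of the cheap enolate at low temperature favouring monoalkylation, the bulk of TIPS holding back oxygen-to-oxygen silyl migration, and both aryl halides being inert to the amide base.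

Step 10
Reactants: 15 3-[3-bromo-2-iodo-4-(triisopropylsilyloxy)phenyl]-1-[2,4-bis(triisopropylsilyloxy)phenyl]propan-1-one; 5 (R)-3,7-dimethyloct-6-en-1-yn-3-ol
Product: 16 3-{3-bromo-2-[(3R)-3-hydroxy-3,7-dimethyloct-6-en-1-yn-1-yl]-4-(triisopropylsilyloxy)phenyl}-1-[2,4-bis(triisopropylsilyloxy)phenyl]propan-1-one
Conditions: 5 (1.4 equiv), PdCl2(PPh3)2 (3 mol %), CuI (5 mol %), Et3N/THF, degassed, 45 °C
Reagents that add atoms: none
Why: Sonogashira coupling, in which zerovalent palladium inserts far faster into the C–I than into the C–Br bond, so only the C4a position is alkynylated and the free tertiary alcohol with its R centre is a spectator.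

Step 11
Reactants: 16 3-{3-bromo-2-[(3R)-3-hydroxy-3,7-dimethyloct-6-en-1-yn-1-yl]-4-(triisopropylsilyloxy)phenyl}-1-[2,4-bis(triisopropylsilyloxy)phenyl]propan-1-one
Product: 17 3-{3-bromo-2-[(1Z,3R)-3-hydroxy-3,7-dimethylocta-1,6-dien-1-yl]-4-(triisopropylsilyloxy)phenyl}-1-[2,4-bis(triisopropylsilyloxy)phenyl]propan-1-one
Conditions: H2 (1 atm), Pd/CaCO3 poisoned with Pb(OAc)2 (Lindlar catalyst), quinoline, EtOAc, rt, stopped after one equivalent of H2
Reagents that add atoms: none
Why: Lindlar semihydrogenation delivers both hydrogens to the same face of the alkyne on the poisoned palladium surface and so should give the Z alkene, while the trisubstituted alkene, the ketone and the aryl bromide are not reduced under these mild conditions.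

Step 12
Reactants: 17 3-{3-bromo-2-[(1Z,3R)-3-hydroxy-3,7-dimethylocta-1,6-dien-1-yl]-4-(triisopropylsilyloxy)phenyl}-1-[2,4-bis(triisopropylsilyloxy)phenyl]propan-1-one
Product: 18 1-[2,4-bis(triisopropylsilyloxy)phenyl]-3-[(2R)-2-methyl-2-(4-methylpent-3-en-1-yl)-8-(triisopropylsilyloxy)-2H-chromen-5-yl]propan-1-one
Conditions: Pd(OAc)2 (5 mol %), 2-(di-tert-butylphosphino)-1,1′-binaphthyl (7 mol %), dried Cs2CO3 (1.5 equiv), toluene (0.03 M), 75 °C, Ar, dark
Reagents that add atoms: none
Why: Zerovalent palladium, formed in situ from Pd(OAc)2 and the bulky electron-rich biaryl phosphine, inserts into the C8a–Br bond, the neighbouring tertiary hydroxyl binds to divalent palladium and is deprotonated by Cs2CO3, and C–O reductive elimination releases the chromene. The closest known reaction type is the intramolecular Buchwald–Hartwig etherification of tertiary alcohols bearing an ortho-bromoaryl group, which gives 2,2-disubstituted chromans. The six-membered pyran ring closes by reductive elimination from a seven-membered oxapalladacycle (Pd, O1, C2, C3, C4, C4a, C8a), whose formation is favoured because the Z alkene fixes oxygen and bromide on the same side. No stereocentre is created, since none of the four bonds at C2 takes part, so the R configuration set in step 1 is carried over unchanged. The alkoxide has no β-hydrogen, which excludes β-hydride elimination and the hydrodebromination that follows from it. The selectivity needed is chemoselectivity, namely ring closure ahead of intermolecular ketone α-arylation and of silyl loss, and it is secured by intramolecularity, dilution, the weak and poorly soluble base and the TIPS ethers.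

Step 13
Reactants: 18 1-[2,4-bis(triisopropylsilyloxy)phenyl]-3-[(2R)-2-methyl-2-(4-methylpent-3-en-1-yl)-8-(triisopropylsilyloxy)-2H-chromen-5-yl]propan-1-one
Product: 19 1-[2,4-bis(triisopropylsilyloxy)phenyl]-3-{(2R)-2-[2-(3,3-dimethyloxiran-2-yl)ethyl]-2-methyl-8-(triisopropylsilyloxy)-2H-chromen-5-yl}propan-1-one (epimers at the oxirane CH)
Conditions: mCPBA (1.0 equiv), NaHCO3, CH2Cl2, −20 → 0 °C, dark
Reagents that add atoms: 3-chloroperbenzoic acid, O=C(OO)c1cccc(Cl)c1
Why: Prilezhaev epoxidation is governed by alkene nucleophilicity and access, so one equivalent of peracid should pick the remote trisubstituted alkene over the C3=C4 alkene, which is only disubstituted and is screened by quaternary C2 and the peri substituent at C5; the new side-chain centre forms without control and is erased in step 14.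

Step 14
Reactants: 19 1-[2,4-bis(triisopropylsilyloxy)phenyl]-3-{(2R)-2-[2-(3,3-dimethyloxiran-2-yl)ethyl]-2-methyl-8-(triisopropylsilyloxy)-2H-chromen-5-yl}propan-1-one
Product: 22 1-[2,4-bis(triisopropylsilyloxy)phenyl]-3-{(2R)-2-[(2E)-4-hydroxy-4-methylpent-2-en-1-yl]-2-methyl-8-(triisopropylsilyloxy)-2H-chromen-5-yl}propan-1-one, via hydroxy selenide 20 (not isolated), via selenoxide 21 (not isolated)
Conditions: PhSeSePh (0.6 equiv), NaBH4 (1.2 equiv), EtOH, rt until gas evolution ends; add 19, 70 °C; then THF, NaHCO3, 30% H2O2 (3 equiv), 0 °C → rt, dark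
Reagents that add atoms: none
Why: Organoselenium conversion of an epoxide into an allylic alcohol, in which the selenolate opens the oxirane by SN2 attack at the less hindered CH carbon, H2O2 gives the selenoxide, and its syn elimination can only take a hydrogen from the neighbouring CH2 group because the carbinol carbon has none, which leads to the E alkene; NaBH4 is fully consumed before the substrate is added, so the ketone is not reduced.

Step 15
Reactants: 22 1-[2,4-bis(triisopropylsilyloxy)phenyl]-3-{(2R)-2-[(2E)-4-hydroxy-4-methylpent-2-en-1-yl]-2-methyl-8-(triisopropylsilyloxy)-2H-chromen-5-yl}propan-1-one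
Product: 23 1-(2,4-dihydroxyphenyl)-3-{(2R)-8-hydroxy-2-[(2E)-4-hydroxy-4-methylpent-2-en-1-yl]-2-methyl-2H-chromen-5-yl}propan-1-one (CNP0311864.1)
Conditions: Bu4NF (3.5 equiv), AcOH (3.5 equiv), THF, 0 °C, Ar, dark
Reagents that add atoms: none
Why: Fluoride-induced cleavage of the three aryl silyl ethers is fast at 0 °C, and the acetic acid buffer keeps the phenoxides protonated so that neither the tertiary allylic alcohol nor the chromene nor the oxidation-prone phenols are put at risk.

Compound list
1 | geraniol | CC(C)=CCC/C(C)=C/CO | starting material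
2 | (2R,3R)-2,3-epoxygeraniol | CC(C)=CCC[C@@]1(C)O[C@@H]1CO | intermediate
3 | (2R,3S)-3-(chloromethyl)-2-methyl-2-(4-methylpent-3-en-1-yl)oxirane | CC(C)=CCC[C@@]1(C)O[C@@H]1CCl | intermediate
4 | lithium (3R)-1-chloro-3,7-dimethylocta-1,6-dien-3-olate (alkene geometry irrelevant, not isolated) | CC(C)=CCC[C@](O[Li])(C)C=CCl | intermediate
5 | (R)-3,7-dimethyloct-6-en-1-yn-3-ol | CC(C)=CCC[C@](O)(C)C#C | intermediate
6 | methyl 3-bromo-4-hydroxybenzoate | COC(=O)c1ccc(O)c(Br)c1 | starting material
7 | methyl 3-bromo-4-(triisopropylsilyloxy)benzoate | COC(=O)c1ccc(O[Si](C(C)C)(C(C)C)C(C)C)c(Br)c1 | intermediate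
8 | [2-bromo-6-(methoxycarbonyl)-3-(triisopropylsilyloxy)phenyl]magnesium chloride (not isolated) | COC(=O)c1ccc(O[Si](C(C)C)(C(C)C)C(C)C)c(Br)c1[Mg]Cl | intermediate
9 | methyl 3-bromo-2-iodo-4-(triisopropylsilyloxy)benzoate | COC(=O)c1ccc(O[Si](C(C)C)(C(C)C)C(C)C)c(Br)c1I | intermediate
10 | [3-bromo-2-iodo-4-(triisopropylsilyloxy)phenyl]methanol | OCc1ccc(O[Si](C(C)C)(C(C)C)C(C)C)c(Br)c1I | intermediate
11 | [2-bromo-4-(bromomethyl)-3-iodophenoxy]triisopropylsilane | BrCc1ccc(O[Si](C(C)C)(C(C)C)C(C)C)c(Br)c1I | intermediate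
12 | 2,4-dihydroxyacetophenone | CC(=O)c1ccc(O)cc1O | starting material
13 | 1-[2,4-bis(triisopropylsilyloxy)phenyl]ethan-1-one | CC(=O)c1ccc(O[Si](C(C)C)(C(C)C)C(C)C)cc1O[Si](C(C)C)(C(C)C)C(C)C | intermediate
14 | lithium enolate of 13 (not isolated) | [Li]OC(=C)c1ccc(O[Si](C(C)C)(C(C)C)C(C)C)cc1O[Si](C(C)C)(C(C)C)C(C)C | intermediate
15 | 3-[3-bromo-2-iodo-4-(triisopropylsilyloxy)phenyl]-1-[2,4-bis(triisopropylsilyloxy)phenyl]propan-1-one | O=C(CCc1ccc(O[Si](C(C)C)(C(C)C)C(C)C)c(Br)c1I)c1ccc(O[Si](C(C)C)(C(C)C)C(C)C)cc1O[Si](C(C)C)(C(C)C)C(C)C | intermediate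
16 | 3-{3-bromo-2-[(3R)-3-hydroxy-3,7-dimethyloct-6-en-1-yn-1-yl]-4-(triisopropylsilyloxy)phenyl}-1-[2,4-bis(triisopropylsilyloxy)phenyl]propan-1-one | CC(C)=CCC[C@](O)(C)C#Cc1c(Br)c(O[Si](C(C)C)(C(C)C)C(C)C)ccc1CCC(=O)c1ccc(O[Si](C(C)C)(C(C)C)C(C)C)cc1O[Si](C(C)C)(C(C)C)C(C)C | intermediate
17 | 3-{3-bromo-2-[(1Z,3R)-3-hydroxy-3,7-dimethylocta-1,6-dien-1-yl]-4-(triisopropylsilyloxy)phenyl}-1-[2,4-bis(triisopropylsilyloxy)phenyl]propan-1-one (precursor of the key step) | CC(C)=CCC[C@](O)(C)/C=C\c1c(Br)c(O[Si](C(C)C)(C(C)C)C(C)C)ccc1CCC(=O)c1ccc(O[Si](C(C)C)(C(C)C)C(C)C)cc1O[Si](C(C)C)(C(C)C)C(C)C | intermediate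
18 | 1-[2,4-bis(triisopropylsilyloxy)phenyl]-3-[(2R)-2-methyl-2-(4-methylpent-3-en-1-yl)-8-(triisopropylsilyloxy)-2H-chromen-5-yl]propan-1-one (product of the key step) | CC(C)=CCC[C@]1(C)C=Cc2c(CCC(=O)c3ccc(O[Si](C(C)C)(C(C)C)C(C)C)cc3O[Si](C(C)C)(C(C)C)C(C)C)ccc(O[Si](C(C)C)(C(C)C)C(C)C)c2O1 | intermediate
19 | side-chain epoxide of 18 (2R; epimers at the oxirane CH) | CC1(C)OC1CC[C@]2(C)C=Cc3c(CCC(=O)c4ccc(O[Si](C(C)C)(C(C)C)C(C)C)cc4O[Si](C(C)C)(C(C)C)C(C)C)ccc(O[Si](C(C)C)(C(C)C)C(C)C)c3O2 | intermediate
20 | hydroxy selenide, 2-[4-hydroxy-4-methyl-3-(phenylselanyl)pentyl] chromene (2R; not isolated) | CC(C)(O)C([Se]c1ccccc1)CC[C@]2(C)C=Cc3c(CCC(=O)c4ccc(O[Si](C(C)C)(C(C)C)C(C)C)cc4O[Si](C(C)C)(C(C)C)C(C)C)ccc(O[Si](C(C)C)(C(C)C)C(C)C)c3O2 | intermediate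
21 | selenoxide of 20 (2R; not isolated) | CC(C)(O)C([Se](=O)c1ccccc1)CC[C@]2(C)C=Cc3c(CCC(=O)c4ccc(O[Si](C(C)C)(C(C)C)C(C)C)cc4O[Si](C(C)C)(C(C)C)C(C)C)ccc(O[Si](C(C)C)(C(C)C)C(C)C)c3O2 | intermediate
22 | 1-[2,4-bis(triisopropylsilyloxy)phenyl]-3-{(2R)-2-[(2E)-4-hydroxy-4-methylpent-2-en-1-yl]-2-methyl-8-(triisopropylsilyloxy)-2H-chromen-5-yl}propan-1-one | CC(C)(O)/C=C/C[C@]1(C)C=Cc2c(CCC(=O)c3ccc(O[Si](C(C)C)(C(C)C)C(C)C)cc3O[Si](C(C)C)(C(C)C)C(C)C)ccc(O[Si](C(C)C)(C(C)C)C(C)C)c2O1 | intermediate
23 | 1-(2,4-dihydroxyphenyl)-3-{(2R)-8-hydroxy-2-[(2E)-4-hydroxy-4-methylpent-2-en-1-yl]-2-methyl-2H-chromen-5-yl}propan-1-one | CC(C)(O)/C=C/C[C@]1(C)C=Cc2c(CCC(=O)c3ccc(O)cc3O)ccc(O)c2O1 | target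

Total step count: 15.
Longest linear sequence: 11 steps (6 → 23 through steps 4–7 and 9–15).

The three steps most likely to fail

1. **Step 12.**
   - What may go wrong: zerovalent palladium may insert slowly into the doubly ortho-substituted, electron-rich C8a–Br bond. C–O reductive elimination may be slow. The arylpalladium species may be captured by the ketone enolate of a second molecule. Carbonate may strip silyl groups.
   - Fallback: the pyran is closed before ring B is attached, on a smaller substrate that has no enolisable ketone, and the arm is built afterwards. It sets out from 10 and comes back at 18. Alcohol 10 is silylated (TBSCl, imidazole, DMF) to the benzylic TBS ether F1. This is coupled with 5 as in step 10 to the alkyne F2, semihydrogenated as in step 11 to the Z-allylic alcohol F3, and cyclised as in step 12 to the chromene silyl ether F4. Pyridinium p-toluenesulfonate in EtOH removes only the alkyl silyl ether and gives the chromenyl methanol F5. Appel bromination gives the chromenylmethyl bromide F6. Alkylation of enolate 14 with this bromide, as in step 9, gives 18.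

2. **Step 5.**
   - What may go wrong: metalation may be incomplete, it may go to the less hindered position ortho to the ester, or magnesium halide may be lost to form an aryne.
   - Fallback: the preformed arylmagnesium is replaced by kinetic lithiation with capture in situ, followed by ipso-iodination. It sets out from 7 and comes back at 9. Compound 7 and B(OiPr)3 are treated together with LiTMP (lithium 2,2,6,6-tetramethylpiperidide) in THF at −78 °C. The aryllithium is then borylated before it can eliminate or attack an ester, and mild hydrolysis gives the arylboronic acid F7. Iododeboronation with NaI and TsN(Cl)Na (chloramine-T) in aqueous THF then gives 9.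

3. **Step 13.**
   - What may go wrong: the peracid may also oxidise the C3=C4 alkene, or it may cause Baeyer–Villiger oxidation of the electron-rich aryl ketone.
   - Fallback: the peracid is replaced by osmylation, which discriminates more strongly in favour of the accessible trisubstituted alkene. It sets out from 18 and comes back at 20. Upjohn dihydroxylation (K2OsO2(OH)4 cat., N-methylmorpholine N-oxide, acetone/H2O, 0 °C) gives the side-chain diol F8. MsCl and Et3N in CH2Cl2 at −10 °C sulfonylate only the secondary hydroxyl and give the hydroxy mesylate F9. The selenolate prepared as in step 14 then replaces the mesylate at the CH carbon, directly or through 19 formed in the flask. This gives hydroxy selenide 20, which is oxidised and eliminated as in step 14.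

Further compounds
F1 | step 12 | {[3-bromo-2-iodo-4-(triisopropylsilyloxy)phenyl]methoxy}(tert-butyl)dimethylsilane | CC(C)(C)[Si](C)(C)OCc1ccc(O[Si](C(C)C)(C(C)C)C(C)C)c(Br)c1I
F2 | step 12 | (3R)-1-[2-bromo-6-(tert-butyldimethylsilyloxymethyl)-3-(triisopropylsilyloxy)phenyl]-3,7-dimethyloct-6-en-1-yn-3-ol | CC(C)=CCC[C@](O)(C)C#Cc1c(Br)c(O[Si](C(C)C)(C(C)C)C(C)C)ccc1CO[Si](C)(C)C(C)(C)C
F3 | step 12 | (1Z,3R)-1-[2-bromo-6-(tert-butyldimethylsilyloxymethyl)-3-(triisopropylsilyloxy)phenyl]-3,7-dimethylocta-1,6-dien-3-ol | CC(C)=CCC[C@](O)(C)/C=C\c1c(Br)c(O[Si](C(C)C)(C(C)C)C(C)C)ccc1CO[Si](C)(C)C(C)(C)C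
F4 | step 12 | (2R)-5-(tert-butyldimethylsilyloxymethyl)-2-methyl-2-(4-methylpent-3-en-1-yl)-8-(triisopropylsilyloxy)-2H-chromene | CC(C)=CCC[C@]1(C)C=Cc2c(CO[Si](C)(C)C(C)(C)C)ccc(O[Si](C(C)C)(C(C)C)C(C)C)c2O1
F5 | step 12 | [(2R)-2-methyl-2-(4-methylpent-3-en-1-yl)-8-(triisopropylsilyloxy)-2H-chromen-5-yl]methanol | CC(C)=CCC[C@]1(C)C=Cc2c(CO)ccc(O[Si](C(C)C)(C(C)C)C(C)C)c2O1
F6 | step 12 | (2R)-5-(bromomethyl)-2-methyl-2-(4-methylpent-3-en-1-yl)-8-(triisopropylsilyloxy)-2H-chromene | CC(C)=CCC[C@]1(C)C=Cc2c(CBr)ccc(O[Si](C(C)C)(C(C)C)C(C)C)c2O1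
F7 | step 5 | [2-bromo-6-(methoxycarbonyl)-3-(triisopropylsilyloxy)phenyl]boronic acid | COC(=O)c1ccc(O[Si](C(C)C)(C(C)C)C(C)C)c(Br)c1B(O)O
F8 | step 13 | 1-[2,4-bis(triisopropylsilyloxy)phenyl]-3-[(2R)-2-(3,4-dihydroxy-4-methylpentyl)-2-methyl-8-(triisopropylsilyloxy)-2H-chromen-5-yl]propan-1-one (epimers at the secondary carbinol) | CC(C)(O)C(O)CC[C@]1(C)C=Cc2c(CCC(=O)c3ccc(O[Si](C(C)C)(C(C)C)C(C)C)cc3O[Si](C(C)C)(C(C)C)C(C)C)ccc(O[Si](C(C)C)(C(C)C)C(C)C)c2O1
F9 | step 13 | secondary methanesulfonate of F8 | CC(C)(O)C(OS(C)(=O)=O)CC[C@]1(C)C=Cc2c(CCC(=O)c3ccc(O[Si](C(C)C)(C(C)C)C(C)C)cc3O[Si](C(C)C)(C(C)C)C(C)C)ccc(O[Si](C(C)C)(C(C)C)C(C)C)c2O1
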